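The plan cuts the seven-membered ring of the hydroazulene twice: at the C3a–C4 bond, where the C4 oxygen lies β to a C3 carbonyl (retro-aldol), and at the C6=C7 ring olefin (retro-metathesis). The key step is thus a one-flask [4+3] annulation: the regiodefined zinc enolate of (R)-3-allyl-3-methylcyclopentanone adds to 3-methylbut-3-enal, and the diene so formed is closed by ruthenium-catalysed ring-closing metathesis to the trans-fused bicyclic β-hydroxy ketone, with C3a and C4 set in the aldol. The precursors are only a cyclopentenyl silyl ether carrying the C8a quaternary centre and a five-carbon β,γ-unsaturated aldehyde; isopropyl addition at C3 and salicyloyl transfer to O4 complete the target.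

Key step: step 4

Remark: hydroazulene numbering is used (C1, C2 ring CH2; C3 carries OH and isopropyl; C3a ring-fusion CH; C4 carries the ester oxygen; C5 CH2; C6 carries the ring methyl; C7 olefinic CH; C8 CH2; C8a carries the angular methyl), and the target is taken as the (3R,3aS,4S,8aR) enantiomer written in the SMILES.

Step 1
Reactants: 1 3-ethoxycyclopent-2-en-1-one; 2 prop-2-en-1-ylmagnesium bromide (allylmagnesium bromide)
Product: 3 3-(prop-2-en-1-yl)cyclopent-2-en-1-one
Conditions: THF, 0 °C; then 1 M HCl, 0 °C, short contact
Reagents that add atoms: water, O
Why: 1,2-addition of the allyl Grignard reagent to the vinylogous ester followed by acid-induced loss of ethanol with carbonyl transposition (Stork–Danheiser sequence) should give the β-allyl enone, brief cold acid keeping the skipped alkene out of conjugation; no stereocentre is formed.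

Step 2
Reactants: 3 3-(prop-2-en-1-yl)cyclopent-2-en-1-one
Product: 4 (R)-trimethyl{[3-methyl-3-(prop-2-en-1-yl)cyclopent-1-en-1-yl]oxy}silane
Conditions: Me3Al, copper thiophene-2-carboxylate (2 mol %), chiral biphenol-derived phosphoramidite ligand (4 mol %, the antipode that gives the R centre), Et2O, −30 °C; then Me3SiOTf, THF, 0 °C; non-acidic work-up
Reagents that add atoms: trimethylaluminium, C[Al](C)C; trimethylsilyl trifluoromethanesulfonate, C[Si](C)(C)OS(=O)(=O)C(F)(F)F
Why: Copper-catalysed asymmetric conjugate addition of Me3Al to the β-substituted enone, in which the chiral phosphoramidite–copper complex delivers methyl to one enantiotopic face of the future C8a, should set the R quaternary centre, and silylation of the aluminium enolate fixes the enolate double bond on the future C3a side.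

Step 3
Reactants: 5 3-methylbut-3-en-1-ol
Product: 6 3-methylbut-3-enal
Conditions: Dess–Martin periodinane, pyridine, CH2Cl2, 0 °C; used at once as a dried solution
Reagents that add atoms: none
Why: Dess–Martin oxidation of the homoallylic alcohol under pyridine buffering should give the β,γ-unsaturated aldehyde without migration of the double bond into conjugation; no stereocentre is formed.

Step 4
Reactants: 4 (R)-trimethyl{[3-methyl-3-(prop-2-en-1-yl)cyclopent-1-en-1-yl]oxy}silane; 6 3-methylbut-3-enal
Product: 9 (3aS,4S,8aR)-4-hydroxy-6,8a-dimethyl-1,2,3a,4,5,8-hexahydroazulen-3(8aH)-one (trans-fused; ketone at C3, hydroxyl at C4, C6=C7 olefin), via chlorozinc enolate 7 (not isolated), via anti-aldol adduct 8 (not isolated)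
Conditions: MeLi, THF, 0 °C; ZnCl2, −78 °C; 6, −78 to −20 °C; AcOH; then CH2Cl2 (high dilution), second-generation Grubbs catalyst (5 mol %), 40 °C
Reagents that add atoms: none
Why: MeLi cleaves the O–Si bond of 4 to the regiodefined lithium enolate, ZnCl2 turns it into zinc enolate 7, and 7 adds to aldehyde 6 through a chelated Zimmerman–Traxler chair to give, after protonation, aldol 8, whose allyl CH and methallyl carbon are then joined by the ruthenium carbene in a ring-closing olefin metathesis with loss of ethene, so that the C3a–C4 bond and the C6=C7 double bond are both formed in one flask (a formal [4+3] annulation). The closest known reaction types are the zinc-mediated directed aldol addition of enolates released from enol silanes and ring-closing metathesis to trisubstituted cycloheptenes. The seven-membered ring is closed in the metathesis event (union of a monosubstituted with a 1,1-disubstituted alkene), and ring closure allows only the cis ring olefin. C4 (S) is set relative to C3a by the ring-locked E geometry of the enolate, which in the equilibrating zinc chelate puts the aldehyde substituent equatorial and should give the anti aldol; C3a (S) is set relative to C8a by approach of the aldehyde to the enolate face carrying the small methyl group and away from the longer allyl arm, which leads to the trans ring fusion. The step needs enolate regiocontrol (secured by the enol silane from step 2), anti simple diastereoselection (secured by the cyclic enolate) and the face selectivity just named, which rests only on the size difference methyl versus allyl and is the weakest control element; the cis-fused diastereomer would be removed by chromatography of 9. Protonation of the aldolate before the neutral metathesis keeps C3a and C4 from equilibrating further, and the pre-set C8a centre is not touched.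

Step 5
Reactants: 9 (3aS,4S,8aR)-4-hydroxy-6,8a-dimethyl-1,2,3a,4,5,8-hexahydroazulen-3(8aH)-one
Product: 10 (3R,3aS,4S,8aR)-6,8a-dimethyl-3-(propan-2-yl)-1,2,3a,4,5,8-hexahydroazulene-3,4(8aH)-diol (the free diol of the target)
Conditions: iPrMgCl (excess), anhydrous CeCl3, THF, −78 to 0 °C; then water
Reagents that add atoms: isopropylmagnesium chloride, CC(C)[Mg]Cl
Why: The organocerium reagent formed from iPrMgCl and CeCl3 should add to the hindered, enolisable ketone (1,2-addition) instead of deprotonating or reducing it, and it should attack C3 from the face opposite the angular C8a methyl and the C3a–C4 bond carrying the metal alkoxide, so that the new hydroxyl is cis to the methyl as required for 3R.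

Step 6
Reactants: 10 (3R,3aS,4S,8aR)-6,8a-dimethyl-3-(propan-2-yl)-1,2,3a,4,5,8-hexahydroazulene-3,4(8aH)-diol; 11 2,2-dimethyl-4H-1,3-benzodioxin-4-one
Product: 12 (3R,3aS,4S,8aR)-3-hydroxy-6,8a-dimethyl-3-(propan-2-yl)-1,2,3,3a,4,5,8,8a-octahydroazulen-4-yl 2-hydroxybenzoate
Conditions: NaN(SiMe3)2 (1.1 equiv), THF, 0 °C; 11, 0 °C to rt; then AcOH
Reagents that add atoms: none
Why: The sodium alkoxide of the secondary C4 hydroxyl should open the benzodioxinone at its carbonyl (alkoxide acyl transfer with loss of acetone), which frees the phenol and gives the salicylate directly, while the tertiary C3 alkoxide is too hindered to compete and no stereocentre is touched.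

Compound list
1 | 3-ethoxycyclopent-2-en-1-one | CCOC1=CC(=O)CC1 | starting material
2 | prop-2-en-1-ylmagnesium bromide | C=CC[Mg]Br | starting material
3 | 3-(prop-2-en-1-yl)cyclopent-2-en-1-one | C=CCC1=CC(=O)CC1 | intermediate
4 | (R)-trimethyl{[3-methyl-3-(prop-2-en-1-yl)cyclopent-1-en-1-yl]oxy}silane | C=CC[C@@]1(C)CCC(O[Si](C)(C)C)=C1 | intermediate
5 | 3-methylbut-3-en-1-ol | CC(=C)CCO | starting material
6 | 3-methylbut-3-enal | CC(=C)CC=O | intermediate
7 | chlorozinc enolate of (R)-3-methyl-3-(prop-2-en-1-yl)cyclopentanone, enolate double bond toward the quaternary carbon | C=CC[C@@]1(C)CCC(O[Zn]Cl)=C1 | intermediate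
8 | (2S,3R)-2-[(1S)-1-hydroxy-3-methylbut-3-en-1-yl]-3-methyl-3-(prop-2-en-1-yl)cyclopentan-1-one | C=CC[C@@]1(C)CCC(=O)[C@@H]1[C@@H](O)CC(C)=C | intermediate
9 | (3aS,4S,8aR)-4-hydroxy-6,8a-dimethyl-1,2,3a,4,5,8-hexahydroazulen-3(8aH)-one | CC1=CC[C@@]2(C)CCC(=O)[C@@H]2[C@@H](O)C1 | intermediate
10 | (3R,3aS,4S,8aR)-6,8a-dimethyl-3-(propan-2-yl)-1,2,3a,4,5,8-hexahydroazulene-3,4(8aH)-diol | CC1=CC[C@@]2(C)CC[C@@](O)(C(C)C)[C@@H]2[C@@H](O)C1 | intermediate
11 | 2,2-dimethyl-4H-1,3-benzodioxin-4-one | CC1(C)OC(=O)c2ccccc2O1 | starting material
12 | (3R,3aS,4S,8aR)-3-hydroxy-6,8a-dimethyl-3-(propan-2-yl)-1,2,3,3a,4,5,8,8a-octahydroazulen-4-yl 2-hydroxybenzoate | CC1=CC[C@@]2(C)CC[C@@](O)(C(C)C)[C@@H]2[C@@H](OC(=O)c2ccccc2O)C1 | target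

Total step count: 6. Longest linear sequence: 5 steps (steps 1, 2, 4, 5, 6); step 3 prepares the aldehyde partner.

Steps most likely to fail

Step 4. The aldehyde may add to both faces of the enolate with little discrimination, because the neighbouring quaternary carbon offers only methyl against allyl, and this would divert material into the cis-fused series. The β,γ-unsaturated aldehyde may also suffer double-bond migration or self-condensation under the basic enolate. Fallback: set out from 4 and exchange silicon with SiCl4 and catalytic Hg(OAc)2 to the trichlorosilyl enolate F1. F1 is then used in a Lewis-base-catalysed aldol addition to 6 with a chiral phosphoramide catalyst. In its closed, catalyst-bound transition state the catalyst, not the substrate, should choose the enolate face, the E enolate should again give the anti adduct, and the conditions are non-basic. The adduct is compound 8, now isolated, and it is closed separately with second-generation Grubbs catalyst, which rejoins the route at 9.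

Step 5. Enolisation or retro-aldol cleavage of the β-alkoxide ketone, and hydride transfer from the isopropyl reagent, may outrun addition to the hindered carbonyl. Fallback: set out from 9 and add 2-propenylmagnesium bromide with CeCl3 in THF at −78 °C, a smaller sp2 nucleophile that is not a hydride donor, to give the isopropenyl carbinol F2. The 1,1-disubstituted alkene of F2 is then saturated with H2 and RhCl(PPh3)3, which should leave the trisubstituted ring alkene, and the route is rejoined at 10.

Step 2. On a five-membered enone the conjugate addition may proceed with insufficient enantioselectivity, the skipped diene may isomerise, or the aluminium enolate may resist silylation. Fallback: set out from 3 and carry out a racemic conjugate addition with Me2CuLi and Me3SiCl, which gives 4 together with the (S)-enol silane F3. The mixture is taken through step 4 unchanged, where F3 passes through the mirror-image zinc enolate F4 and the mirror-image aldol adduct F5 to the enantiomeric hydroxy ketone F6, formed beside 9. Candida antarctica lipase B with vinyl acetate should then acetylate F6 selectively to acetate F7, as the empirical lipase rule for secondary alcohols predicts for the 4R alcohol, and unreacted 9 is separated and carried on, which rejoins the route at 9.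

Further compounds
F1 | step 4 | (R)-trichloro{[3-methyl-3-(prop-2-en-1-yl)cyclopent-1-en-1-yl]oxy}silane | C=CC[C@@]1(C)CCC(O[Si](Cl)(Cl)Cl)=C1
F2 | step 5 | (3S,3aS,4S,8aR)-6,8a-dimethyl-3-(prop-1-en-2-yl)-1,2,3a,4,5,8-hexahydroazulene-3,4(8aH)-diol | CC1=CC[C@@]2(C)CC[C@@](O)(C(C)=C)[C@@H]2[C@@H](O)C1
F3 | step 2 | (S)-trimethyl{[3-methyl-3-(prop-2-en-1-yl)cyclopent-1-en-1-yl]oxy}silane | C=CC[C@]1(C)CCC(O[Si](C)(C)C)=C1
F4 | step 2 | chlorozinc enolate of (S)-3-methyl-3-(prop-2-en-1-yl)cyclopentanone | C=CC[C@]1(C)CCC(O[Zn]Cl)=C1
F5 | step 2 | (2R,3S)-2-[(1R)-1-hydroxy-3-methylbut-3-en-1-yl]-3-methyl-3-(prop-2-en-1-yl)cyclopentan-1-one | C=CC[C@]1(C)CCC(=O)[C@H]1[C@H](O)CC(C)=C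
F6 | step 2 | (3aR,4R,8aS)-4-hydroxy-6,8a-dimethyl-1,2,3a,4,5,8-hexahydroazulen-3(8aH)-one | CC1=CC[C@]2(C)CCC(=O)[C@H]2[C@H](O)C1
F7 | step 2 | (3aR,4R,8aS)-6,8a-dimethyl-3-oxo-1,2,3,3a,4,5,8,8a-octahydroazulen-4-yl acetate | CC1=CC[C@]2(C)CCC(=O)[C@H]2[C@H](OC(C)=O)C1
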